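## Retrosynthetic overview

1. Target ⇒ a 2-substituted 1,4-benzoquinone + 2,5-bis(trimethylsilyloxy)furan (Diels–Alder/aromatisation builds the second six-membered ring last); the quinone comes from a 2,5-dimethoxyphenyl group by oxidative demethylation.
2. Tertiary angelate ⇒ tertiary cyclobutanol + angelic anhydride (alkoxide acylation).
3. Ring CH2 next to the carbinol ⇒ CH–O-aroyl: a secondary 3-(trifluoromethyl)benzoyloxy group acts as stereo-relay and is then removed by photoinduced electron transfer.
4. Cyclobutane (key bond C(OH)(Ar)–CMe2, quaternary stereocentre) ⇒ α-acyloxy aryl ketone, by Norrish–Yang photocyclisation under control of the α-stereocentre.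
5. Ketone ⇒ D-leucic acid (all six carbons of the dimethylcyclobutane and the only bought stereocentre) + 1,4-dimethoxybenzene. Ring order: benzene ring (bought) → cyclobutane → second six-membered ring.

Assumption: all compounds marked "starting material" in the list are taken as catalogue chemicals, and the naphthazarin is drawn as the tautomer of the given SMILES (its tautomers interconvert rapidly).

## Route

Step 1
Reactants: 1 (R)-2-hydroxy-4-methylpentanoic acid (D-leucic acid); 2 1,4-dimethoxybenzene
Product: 6 (R)-1-(2,5-dimethoxyphenyl)-2-hydroxy-4-methylpentan-1-one, via 2,5-dimethoxyphenyllithium 3 (not isolated), via dilithium (R)-4-methyl-2-oxidopentanoate 4 (not isolated), via trilithium gem-diolate adduct 5 (not isolated)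
Conditions: 2 (3.4 equiv), n-BuLi (3.3 equiv), THF, 0 °C → rt, 2 h; then 1, −78 °C → rt, 4 h; inverse quench into cold 1 M HCl
Reagents that add atoms: none
Why: Directed ortho-lithiation followed by organolithium addition to a lithium carboxylate (ketone synthesis through gem-diolate 5, which cannot over-add); the α-alkoxide dianion 4 cannot enolise, so the bought (R) centre is carried through unchanged.

Step 2
Reactants: 6 (R)-1-(2,5-dimethoxyphenyl)-2-hydroxy-4-methylpentan-1-one
Product: 7 (R)-1-(2,5-dimethoxyphenyl)-4-methyl-1-oxopentan-2-yl 3-(trifluoromethyl)benzoate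
Conditions: 3-(trifluoromethyl)benzoyl chloride (1.2 equiv), pyridine (2 equiv), CH2Cl2, 0 °C → rt
Reagents that add atoms: 3-(trifluoromethyl)benzoyl chloride, O=C(Cl)c1cccc(c1)C(F)(F)F
Why: Acyl chloride esterification of the secondary α-hydroxyl under conditions too weakly basic to enolise the ketone, so the (R) centre is retained, and the electron-poor benzoate then serves as hydrogen-bond acceptor in step 3 and as reductive leaving group in step 4.

Step 3
Reactants: 7 (R)-1-(2,5-dimethoxyphenyl)-4-methyl-1-oxopentan-2-yl 3-(trifluoromethyl)benzoate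
Product: 9 (1R,2R)-2-(2,5-dimethoxyphenyl)-2-hydroxy-3,3-dimethylcyclobutyl 3-(trifluoromethyl)benzoate (hydroxyl cis to the benzoate), via triplet 1,4-biradical 8 (not isolated)
Conditions: hν (350 nm, Pyrex), degassed benzene (0.01 M), 15 °C, to full conversion; chromatographic removal of the minor trans isomer
Reagents that add atoms: none
Why: Proposed new method: an α-acyloxy-directed Norrish–Yang photocyclisation onto a tertiary γ-C–H, in which the excited aryl ketone abstracts the isopropyl methine hydrogen (1,5-hydrogen transfer) to give biradical 8, whose ketyl O–H hydrogen-bonds to the ester carbonyl while the aryl group sits anti to the acyloxy group, so that radical recombination forms the C(OH)(Ar)–CMe2 ring bond with OH cis to the ester and the bought (R) α-carbon sets the new quaternary carbinol centre as (R); the closest known reaction type is the Yang cyclisation of amino-acid-derived α-acylamino aryl ketones to cis-2-acylaminocyclobutanols, which has not been shown for α-acyloxy ketones.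

Step 4
Reactants: 9 (1R,2R)-2-(2,5-dimethoxyphenyl)-2-hydroxy-3,3-dimethylcyclobutyl 3-(trifluoromethyl)benzoate
Product: 10 (R)-1-(2,5-dimethoxyphenyl)-2,2-dimethylcyclobutan-1-ol
Conditions: hν (350 nm, Pyrex), 9-methylcarbazole (1 equiv, recovered), Mg(ClO4)2 (0.2 equiv), i-PrOH/H2O 10:1, N2, rt
Reagents that add atoms: none
Why: Saito-type photosensitised deoxygenation, in which electron transfer from excited 9-methylcarbazole to the electron-poor benzoate, C–O fragmentation and hydrogen-atom transfer from 2-propanol remove the relay oxygen without touching the quaternary (R) carbinol centre, a ring-carbon radical being poorly aligned for ring-opening β-scission.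

Step 5
Reactants: 10 (R)-1-(2,5-dimethoxyphenyl)-2,2-dimethylcyclobutan-1-ol; 11 angelic anhydride ((Z)-2-methylbut-2-enoic anhydride)
Product: 13 (R)-1-(2,5-dimethoxyphenyl)-2,2-dimethylcyclobutyl (Z)-2-methylbut-2-enoate, via lithium cyclobutanolate 12 (not isolated)
Conditions: LiHMDS (1.05 equiv), THF, −78 °C; then 11 (1.5 equiv), −78 → 0 °C; cold 0.1 M HCl work-up
Reagents that add atoms: none
Why: Acylation of the pre-formed lithium alkoxide 12 by the symmetrical anhydride (alkoxide acyl substitution) overcomes the hindrance of the tertiary hydroxyl without a nucleophilic catalyst, which avoids Z-to-E isomerisation of the angelate, and breaks no bond to the stereocentre.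

Step 6
Reactants: 13 (R)-1-(2,5-dimethoxyphenyl)-2,2-dimethylcyclobutyl (Z)-2-methylbut-2-enoate
Product: 14 (R)-1-(3,6-dioxocyclohexa-1,4-dien-1-yl)-2,2-dimethylcyclobutyl (Z)-2-methylbut-2-enoate
Conditions: ceric ammonium nitrate (2.5 equiv), MeCN/H2O 2:1, 0 °C, 15 min
Reagents that add atoms: water, O
Why: Ceric ammonium nitrate oxidative demethylation of the p-dimethoxyarene gives the p-benzoquinone (water delivers both quinone oxygens) and leaves the electron-poor angelate alkene and the tertiary ester untouched.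

Step 7
Reactants: 14 (R)-1-(3,6-dioxocyclohexa-1,4-dien-1-yl)-2,2-dimethylcyclobutyl (Z)-2-methylbut-2-enoate; 15 2,5-bis(trimethylsilyloxy)furan
Product: 18 (R)-1-(5,8-dihydroxy-1,4-dioxo-1,4-dihydronaphthalen-2-yl)-2,2-dimethylcyclobutyl (Z)-2-methylbut-2-enoate (target CNP0326301.1), via oxa-bridged Diels–Alder adduct 16 (not isolated), via 4a,8a-dihydro tetraone tautomer 17 (not isolated)
Conditions: 15 (1.3 equiv), CH2Cl2, −78 → 0 °C; then 1 M HCl, THF, rt
Reagents that add atoms: none
Why: Diels–Alder reaction of the electron-rich bis(silyloxy)furan at the unhindered, unsubstituted C=C of the quinone, then desilylative opening of the oxygen bridge and double enolisation of tetraone 17, builds the second six-membered ring directly at the naphthazarin oxidation level while the remote stereocentre is unaffected.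

## Compound list

1 | (R)-2-hydroxy-4-methylpentanoic acid (D-leucic acid) | CC(C)C[C@@H](O)C(=O)O | starting material
2 | 1,4-dimethoxybenzene | COc1ccc(OC)cc1 | starting material
3 | 2,5-dimethoxyphenyllithium | [Li]c1cc(OC)ccc1OC | intermediate
4 | dilithium (R)-4-methyl-2-oxidopentanoate | [Li+].[Li+].CC(C)C[C@@H]([O-])C(=O)[O-] | intermediate
5 | trilithium (R)-1-(2,5-dimethoxyphenyl)-4-methylpentane-1,1,2-tris(olate) (gem-diolate adduct) | [Li+].[Li+].[Li+].CC(C)C[C@@H]([O-])C([O-])([O-])c1cc(OC)ccc1OC | intermediate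
6 | (R)-1-(2,5-dimethoxyphenyl)-2-hydroxy-4-methylpentan-1-one | CC(C)C[C@@H](O)C(=O)c1cc(OC)ccc1OC | intermediate
7 | (R)-1-(2,5-dimethoxyphenyl)-4-methyl-1-oxopentan-2-yl 3-(trifluoromethyl)benzoate | CC(C)C[C@@H](OC(=O)c1cccc(c1)C(F)(F)F)C(=O)c1cc(OC)ccc1OC | intermediate
8 | (2R)-1-(2,5-dimethoxyphenyl)-1-hydroxy-4-methyl-2-[3-(trifluoromethyl)benzoyloxy]pentane-1,4-diyl (triplet 1,4-biradical) | C[C](C)C[C@@H](OC(=O)c1cccc(c1)C(F)(F)F)[C](O)c1cc(OC)ccc1OC | intermediate
9 | (1R,2R)-2-(2,5-dimethoxyphenyl)-2-hydroxy-3,3-dimethylcyclobutyl 3-(trifluoromethyl)benzoate | O[C@]1(c2cc(OC)ccc2OC)[C@H](OC(=O)c2cccc(c2)C(F)(F)F)CC1(C)C | intermediate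
10 | (R)-1-(2,5-dimethoxyphenyl)-2,2-dimethylcyclobutan-1-ol | O[C@]1(c2cc(OC)ccc2OC)CCC1(C)C | intermediate
11 | angelic anhydride ((Z)-2-methylbut-2-enoic anhydride) | C/C=C(/C)C(=O)OC(=O)/C(C)=C\C | starting material
12 | lithium (R)-1-(2,5-dimethoxyphenyl)-2,2-dimethylcyclobutan-1-olate | [Li+].[O-][C@]1(c2cc(OC)ccc2OC)CCC1(C)C | intermediate
13 | (R)-1-(2,5-dimethoxyphenyl)-2,2-dimethylcyclobutyl (Z)-2-methylbut-2-enoate | C/C=C(/C)C(=O)O[C@]1(c2cc(OC)ccc2OC)CCC1(C)C | intermediate
14 | (R)-1-(3,6-dioxocyclohexa-1,4-dien-1-yl)-2,2-dimethylcyclobutyl (Z)-2-methylbut-2-enoate | C/C=C(/C)C(=O)O[C@]1(C2=CC(=O)C=CC2=O)CCC1(C)C | intermediate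
15 | 2,5-bis(trimethylsilyloxy)furan | C[Si](C)(C)Oc1ccc(O[Si](C)(C)C)o1 | starting material
16 | (R)-1-[5,8-epoxy-1,4-dioxo-5,8-bis(trimethylsilyloxy)-1,4,4a,5,8,8a-hexahydronaphthalen-2-yl]-2,2-dimethylcyclobutyl (Z)-2-methylbut-2-enoate (new ring-fusion and bridgehead centres form as a transient mixture and are left unspecified) | C/C=C(/C)C(=O)O[C@]1(C2=CC(=O)C3C(C2=O)C4(O[Si](C)(C)C)C=CC3(O[Si](C)(C)C)O4)CCC1(C)C | intermediate
17 | (R)-2,2-dimethyl-1-(1,4,5,8-tetraoxo-1,4,4a,5,8,8a-hexahydronaphthalen-2-yl)cyclobutyl (Z)-2-methylbut-2-enoate (4a/8a centres transient, unspecified) | C/C=C(/C)C(=O)O[C@]1(C2=CC(=O)C3C(C2=O)C(=O)C=CC3=O)CCC1(C)C | intermediate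
18 | (R)-1-(5,8-dihydroxy-1,4-dioxo-1,4-dihydronaphthalen-2-yl)-2,2-dimethylcyclobutyl (Z)-2-methylbut-2-enoate | C/C=C(/C)C(=O)O[C@]1(C2=CC(=O)c3c(O)ccc(O)c3C2=O)CCC1(C)C | target

## Step count and risks

Total steps: 7. Longest linear sequence: 7 (1 → 18; 2, 11 and 15 are bought).

Steps most likely to fail:

**Step 3 (the proposed new Yang cyclisation).** Three things are unproven. The dimethoxyaryl ketone has a largely π,π* triplet, so hydrogen abstraction is slow. Biradical 8 can instead fragment (Norrish type II) to isobutene and a phenacyl ester. The cis sense and the level of 1,2-induction by an α-acyloxy group are predicted, not measured. Fallback with known chemistry, setting out from 2 and coming back at 10: 2 is lithiated to 3 as in step 1 and added (3.3 equiv) to commercial N-acetyl-D-leucine to give (R)-N-[1-(2,5-dimethoxyphenyl)-4-methyl-1-oxopentan-2-yl]acetamide F1. Irradiation (350 nm, benzene) is the documented Yang cyclisation of α-acetamido aryl ketones and gives the cis amido alcohol N-[(1R,2R)-2-(2,5-dimethoxyphenyl)-2-hydroxy-3,3-dimethylcyclobutyl]acetamide F2. N-Deacetylation with Schwartz reagent (Cp2Zr(H)Cl, THF, rt, aqueous work-up) gives (1R,2R)-2-amino-1-(2,5-dimethoxyphenyl)-4,4-dimethylcyclobutan-1-ol F3. Hydrodeamination of the primary amine through an isodiazene (anomeric amide reagent, MeCN, 45 °C) then gives 10.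

**Step 4 (photoreductive deoxygenation).** Electron transfer to a hindered cyclobutyl ester next to a free tertiary alcohol is untested, and the secondary cyclobutyl radical must take up hydrogen before it can ring-open. Fallback, setting out from 9 and coming back at 10: methanolysis (K2CO3, MeOH, rt) gives (1R,2R)-1-(2,5-dimethoxyphenyl)-4,4-dimethylcyclobutane-1,2-diol F4. NaH and phenyl isothiocyanate (THF, 0 °C) thiocarbamoylate only the secondary oxygen, with no cyclic thiocarbonate possible, to give O-[(1R,2R)-2-(2,5-dimethoxyphenyl)-2-hydroxy-3,3-dimethylcyclobutyl] N-phenylcarbamothioate F5. A Barton–McCombie tin hydride chain reduction (Bu3SnH 0.5 M, AIBN, toluene, 90 °C) then gives 10.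

**Step 5 (angeloylation).** The tertiary alkoxide is flanked by a quaternary carbon and an ortho-substituted arene, and the acyl donor is hindered and prone to isomerise to the tiglate. Fallback, setting out from 10 and coming back at 13: the Z-alkene is built after the ester bond. DCC-mediated esterification of 10 with 2-[bis(2,2,2-trifluoroethoxy)phosphoryl]propanoic acid (CH2Cl2, rt; acyl transfer through the small phosphono-ketene) gives (R)-1-(2,5-dimethoxyphenyl)-2,2-dimethylcyclobutyl 2-[bis(2,2,2-trifluoroethoxy)phosphoryl]propanoate F6. Still–Gennari olefination with acetaldehyde (KHMDS, 18-crown-6, THF, −78 °C) then gives the Z ester 13.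

Further compounds
F1 | step 3 | (R)-N-[1-(2,5-dimethoxyphenyl)-4-methyl-1-oxopentan-2-yl]acetamide | CC(C)C[C@@H](NC(C)=O)C(=O)c1cc(OC)ccc1OC
F2 | step 3 | N-[(1R,2R)-2-(2,5-dimethoxyphenyl)-2-hydroxy-3,3-dimethylcyclobutyl]acetamide | O[C@]1(c2cc(OC)ccc2OC)[C@H](NC(C)=O)CC1(C)C
F3 | step 3 | (1R,2R)-2-amino-1-(2,5-dimethoxyphenyl)-4,4-dimethylcyclobutan-1-ol | O[C@]1(c2cc(OC)ccc2OC)[C@H](N)CC1(C)C
F4 | step 4 | (1R,2R)-1-(2,5-dimethoxyphenyl)-4,4-dimethylcyclobutane-1,2-diol | O[C@]1(c2cc(OC)ccc2OC)[C@H](O)CC1(C)C
F5 | step 4 | O-[(1R,2R)-2-(2,5-dimethoxyphenyl)-2-hydroxy-3,3-dimethylcyclobutyl] N-phenylcarbamothioate | O[C@]1(c2cc(OC)ccc2OC)[C@H](OC(=S)Nc2ccccc2)CC1(C)C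
F6 | step 5 | (R)-1-(2,5-dimethoxyphenyl)-2,2-dimethylcyclobutyl 2-[bis(2,2,2-trifluoroethoxy)phosphoryl]propanoate (both epimers at the phosphonate carbon) | CC(C(=O)O[C@]1(c2cc(OC)ccc2OC)CCC1(C)C)P(=O)(OCC(F)(F)F)OCC(F)(F)F
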